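The cyclobutane (C5, C6, C11, C10) bears at C5 an exocyclic carbon, C4, so C4 and C5 can be the carbonyl and diazo carbons of a five-membered diazo ketone (C5, C4, C10, C11, C6) in a bicyclo[3.2.1]octene. Photochemical Wolff rearrangement shifts C10 from C4 to C5: one operation forms C5–C10, contracts the ring to the cyclobutane and delivers C4 as an ester. The precursor is a 7-diazobicyclo[3.2.1]oct-3-en-6-one with a C7 silyl ether and a silyl-capped ethynyl group on C11. Atom labels: C1–C3 carry angelate, isovalerate and OH; C4 is CMe2; C5 the cyclobutane CH; C6 and C10 the bridgeheads (C6 next to ketone C7); C8=C9 the alkene; C11 the quaternary C–Me.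

Key step: step 13

Remarks:
- Labels written C1–C11 are the target labels; locants inside systematic names are nomenclature locants.
- "Syn" and "anti" place a C11 substituent relative to the two-carbon bridge (C4–C5) or the three-carbon bridge (C7–C9).
- Centres that are formed as mixtures and destroyed later (the carbinol carbon of 7, C4 of 12 and 24, C3 of 27) are left undefined in the SMILES.
- The C7 carbinol configuration of 16–33 is assumed to result from hydride attack anti to the C11 methyl; it is erased in step 22.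
- Metal enolates, acetylides and ylides generated and consumed in situ are not numbered; covalent intermediates of telescoped operations are.

Step 1
Reactants: 1 3-ethoxycyclohex-2-en-1-one; 2 trimethylsilylacetylene
Product: 4 3-[(trimethylsilyl)ethynyl]cyclohex-2-en-1-one, via ethoxy carbinol 3 (not isolated)
Conditions: n-BuLi, THF, −78 °C; then 1, −78 → 0 °C; then aq. HCl (1 M), rt
Reagents that add atoms: water, O
Why: Stork–Danheiser sequence, in which the lithium acetylide adds 1,2 to the vinylogous ester and acid hydrolysis of the enol ether with loss of water transposes the carbonyl to give the 3-alkynyl enone.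

Step 2
Reactants: 4 3-[(trimethylsilyl)ethynyl]cyclohex-2-en-1-one
Product: 5 (S)-3-methyl-3-[(trimethylsilyl)ethynyl]cyclohexan-1-one
Conditions: MeMgBr, Cu(OTf)2 (3 mol%), chiral imidazolinium salt (N-heterocyclic carbene precursor, 4 mol%, the enantiomer that leads to (S)-5), Et2O, −30 °C
Reagents that add atoms: methylmagnesium bromide, C[Mg]Br
Why: Copper-catalysed asymmetric conjugate addition of a Grignard reagent to a cyclic enynone, which with carbene ligands should go 1,4 and not 1,6, so that the ligand-controlled face of attack sets the quaternary centre C11.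

Step 3
Reactants: 5 (S)-3-methyl-3-[(trimethylsilyl)ethynyl]cyclohexan-1-one
Product: 6 (S)-5-methyl-5-[(trimethylsilyl)ethynyl]cyclohex-2-en-1-one
Conditions: IBX, DMSO–fluorobenzene, 70 °C
Reagents that add atoms: none
Why: IBX dehydrogenation of a ketone, which can desaturate only the CH2–CH2 side because the other α-carbon adjoins the quaternary centre, and this also blocks over-oxidation to a dienone.

Step 4
Reactants: 6 (S)-5-methyl-5-[(trimethylsilyl)ethynyl]cyclohex-2-en-1-one
Product: 7 (5S)-1,5-dimethyl-5-[(trimethylsilyl)ethynyl]cyclohex-2-en-1-ol (both C1 epimers)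
Conditions: MeLi, Et2O, −78 °C
Reagents that add atoms: methyllithium, [Li]C
Why: 1,2-Addition of methyllithium to the enone should give the tertiary allylic alcohol, whose carbinol configuration is lost in the next step, while the alkynylsilane is inert at this temperature.

Step 5
Reactants: 7 (5S)-1,5-dimethyl-5-[(trimethylsilyl)ethynyl]cyclohex-2-en-1-ol
Product: 8 (R)-3,5-dimethyl-5-[(trimethylsilyl)ethynyl]cyclohex-2-en-1-one
Conditions: pyridinium chlorochromate [C5H5NH][CrO3Cl], 4 Å molecular sieves, CH2Cl2, rt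
Reagents that add atoms: pyridinium chlorochromate, [O-][Cr](=O)(=O)Cl.c1cc[nH+]cc1
Why: Dauben oxidative 1,3-transposition, in which the chromate ester of the tertiary allylic alcohol undergoes a [3,3] shift and oxidation to place the carbonyl at C7 and the methyl on C9 (the descriptor changes from S to R only because the ring priorities change).

Step 6
Reactants: 8 (R)-3,5-dimethyl-5-[(trimethylsilyl)ethynyl]cyclohex-2-en-1-one; 9 allyl bromide
Product: 10 (5R,6R)-6-allyl-3,5-dimethyl-5-[(trimethylsilyl)ethynyl]cyclohex-2-en-1-one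
Conditions: LiN(i-Pr)2, THF, −78 °C; then 9, DMPU, −78 → −20 °C
Reagents that add atoms: none
Why: Kinetic α′-deprotonation of the enone (cross-conjugated enolate at C6) and C-allylation, in which the electrophile should enter anti to the C11 methyl, the larger group on the neighbouring quaternary carbon, while any C6 epimer is funnelled in step 8.

Step 7
Reactants: 10 (5R,6R)-6-allyl-3,5-dimethyl-5-[(trimethylsilyl)ethynyl]cyclohex-2-en-1-one
Product: 11 2-[(1R,6R)-4,6-dimethyl-2-oxo-6-[(trimethylsilyl)ethynyl]cyclohex-3-en-1-yl]acetaldehyde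
Conditions: OsO4 (2 mol%), NaIO4, 2,6-lutidine, 1,4-dioxane–H2O, rt
Reagents that add atoms: osmium tetroxide, O=[Os](=O)(=O)=O; sodium periodate, [Na+].[O-]I(=O)(=O)=O
Why: Lemieux–Johnson cleavage, in which OsO4 dihydroxylates the monosubstituted alkene far faster than the conjugated enone or the silylalkyne and periodate cleaves the diol to the aldehyde.

Step 8
Reactants: 11 2-[(1R,6R)-4,6-dimethyl-2-oxo-6-[(trimethylsilyl)ethynyl]cyclohex-3-en-1-yl]acetaldehyde
Product: 12 6-hydroxy-4,8-dimethyl-8-[(trimethylsilyl)ethynyl]bicyclo[3.2.1]oct-3-en-2-one (alkynyl syn to the two-carbon bridge; 6-OH epimers)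
Conditions: DBU, MeCN, 0 °C → rt
Reagents that add atoms: none
Why: Intramolecular vinylogous aldol addition, 5-(enolexo)-exo-trig, in which the extended dienolate attacks the aldehyde through C10, and because enolisation at C6 and the aldol are reversible the mixture should settle on the conjugated bicycle that has the C11 methyl over the flat enone bridge and the slim alkyne beside the new two-carbon bridge.

Step 9
Reactants: 12 6-hydroxy-4,8-dimethyl-8-[(trimethylsilyl)ethynyl]bicyclo[3.2.1]oct-3-en-2-one
Product: 13 4,8-dimethyl-8-[(trimethylsilyl)ethynyl]bicyclo[3.2.1]oct-3-ene-2,6-dione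
Conditions: Dess–Martin periodinane, NaHCO3, CH2Cl2, 0 °C → rt
Reagents that add atoms: none
Why: Dess–Martin oxidation of the secondary alcohol under buffered, non-nucleophilic conditions should give the C4 ketone without retro-Claisen opening of the vinylogous β-diketone.

Step 10
Reactants: 13 4,8-dimethyl-8-[(trimethylsilyl)ethynyl]bicyclo[3.2.1]oct-3-ene-2,6-dione
Product: 15 7-diazo-4,8-dimethyl-8-[(trimethylsilyl)ethynyl]bicyclo[3.2.1]oct-3-ene-2,6-dione, via trifluoroacetyl diketone 14 (not isolated)
Conditions: LiN(SiMe3)2, THF, −78 °C; CF3CO2CH2CF3; then MsN3, Et3N, H2O (1 equiv), MeCN, rt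
Reagents that add atoms: methanesulfonyl azide, CS(=O)(=O)N=[N+]=[N-]
Why: Detrifluoroacetylative diazo transfer (Danheiser), which should occur at C5 because it is the only α-CH2 that can be enolised, C6 and C10 being bridgeheads.

Step 11
Reactants: 15 7-diazo-4,8-dimethyl-8-[(trimethylsilyl)ethynyl]bicyclo[3.2.1]oct-3-ene-2,6-dione
Product: 16 7-diazo-2-hydroxy-4,8-dimethyl-8-[(trimethylsilyl)ethynyl]bicyclo[3.2.1]oct-3-en-6-one (2-OH on the face of the one-carbon bridge)
Conditions: NaBH4, CeCl3·7H2O, MeOH, −78 °C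
Reagents that add atoms: none
Why: Luche 1,2-reduction of the enone, which the α-diazo ketone carbonyl should survive because conjugation with the diazo carbon deactivates it, with hydride entering anti to the C11 methyl.

Step 12
Reactants: 16 7-diazo-2-hydroxy-4,8-dimethyl-8-[(trimethylsilyl)ethynyl]bicyclo[3.2.1]oct-3-en-6-one
Product: 17 2-[(tert-butyldimethylsilyl)oxy]-7-diazo-4,8-dimethyl-8-[(trimethylsilyl)ethynyl]bicyclo[3.2.1]oct-3-en-6-one
Conditions: t-BuMe2SiOTf, 2,6-lutidine, CH2Cl2, −78 → 0 °C
Reagents that add atoms: tert-butyldimethylsilyl triflate, CC(C)(C)[Si](C)(C)OS(=O)(=O)C(F)(F)F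
Why: Silylation of the hindered allylic alcohol with a silyl triflate and a hindered base, conditions that diazo carbonyl compounds tolerate, so that neither an enone chromophore nor a free hydroxyl is present during photolysis.

Step 13
Reactants: 17 2-[(tert-butyldimethylsilyl)oxy]-7-diazo-4,8-dimethyl-8-[(trimethylsilyl)ethynyl]bicyclo[3.2.1]oct-3-en-6-one
Product: 20 methyl 4-[(tert-butyldimethylsilyl)oxy]-7-ethynyl-2,7-dimethylbicyclo[3.1.1]hept-2-ene-6-carboxylate (ester cis to ethynyl on the cyclobutane), via ketene 18 (not isolated), via silylalkynyl ester 19 (not isolated)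
Conditions: hν (medium-pressure Hg lamp, Pyrex filter), MeOH, 0 °C; then K2CO3, rt
Reagents that add atoms: methanol, CO
Why: Excitation of the α-diazo ketone expels N2 and, because the five-membered ring locks the s-Z geometry, C10 shifts from C4 to the carbene carbon C5 in concert to give ketene 18, which methanol traps as the ester. This is the photochemical Wolff ring contraction known for bicyclic α-diazo ketones on the way to bicyclo[2.1.1]hexane and bicyclo[3.1.1]heptane carboxylates. The cyclobutane is not closed end to end but results from the 1,2-shift that contracts the cyclopentanone ring, and C10 migrates with retention. The new stereocentre C5 should be set when the ketene-derived enol is protonated from the face of the C7–C9 bridge, away from the alkynyl rod on C11 and unhindered by the C7 silyl ether that points to the other side; this places the ester cis to the alkyne and is the kinetic epimer, so equilibrating base is avoided afterwards. The rearrangement must outrun O–H insertion and enone photochemistry, which the locked geometry and the C7 silyl ether secure; the alkynyl silyl cap, kept on the precursor to protect the acetylenic position in the base-mediated steps before, is then cleaved by K2CO3 in the same methanol solution.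

Step 14
Reactants: 20 methyl 4-[(tert-butyldimethylsilyl)oxy]-7-ethynyl-2,7-dimethylbicyclo[3.1.1]hept-2-ene-6-carboxylate
Product: 22 1-[4-[(tert-butyldimethylsilyl)oxy]-7-ethynyl-2,7-dimethylbicyclo[3.1.1]hept-2-en-6-yl]ethan-1-one, via Weinreb amide 21 (not isolated)
Conditions: MeNHOMe·HCl, i-PrMgCl, THF, −20 °C; then MeMgBr, 0 °C
Reagents that add atoms: methylmagnesium bromide, C[Mg]Br
Why: Ester to Weinreb amide with the magnesium amide, then Grignard addition halted at the chelated tetrahedral intermediate should give the methyl ketone, the acetylenic proton only consuming one extra equivalent of Grignard reagent and C5 never meeting an equilibrating base.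

Step 15
Reactants: 22 1-[4-[(tert-butyldimethylsilyl)oxy]-7-ethynyl-2,7-dimethylbicyclo[3.1.1]hept-2-en-6-yl]ethan-1-one
Product: 24 2-[4-[(tert-butyldimethylsilyl)oxy]-7-ethynyl-2,7-dimethylbicyclo[3.1.1]hept-2-en-6-yl]propanal (C4 epimers), via enol ether 23 (not isolated)
Conditions: Ph3P(CH2OMe)Cl, KN(SiMe3)2, THF, 0 °C → rt; then TsOH·H2O (cat.), acetone–H2O, rt
Reagents that add atoms: (methoxymethyl)triphenylphosphonium chloride, COC[P+](c1ccccc1)(c1ccccc1)c1ccccc1.[Cl-]; water, O
Why: Wittig methoxymethylenation followed by mild hydrolysis of the enol ether is a one-carbon homologation that never places a cation or a radical on C4, so the cyclobutylcarbinyl position cannot rearrange or fragment.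

Step 16
Reactants: 24 2-[4-[(tert-butyldimethylsilyl)oxy]-7-ethynyl-2,7-dimethylbicyclo[3.1.1]hept-2-en-6-yl]propanal
Product: 25 2-[4-[(tert-butyldimethylsilyl)oxy]-7-ethynyl-2,7-dimethylbicyclo[3.1.1]hept-2-en-6-yl]-2-methylpropanal
Conditions: KOt-Bu, MeI, THF, 0 °C
Reagents that add atoms: iodomethane, CI
Why: C-Methylation of the α-branched aldehyde enolate should create the quaternary C4, since the enolate has no β-leaving group and the far less acidic alkyne stays untouched.

Step 17
Reactants: 25 2-[4-[(tert-butyldimethylsilyl)oxy]-7-ethynyl-2,7-dimethylbicyclo[3.1.1]hept-2-en-6-yl]-2-methylpropanal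
Product: 26 2-[7-acetyl-4-[(tert-butyldimethylsilyl)oxy]-2,7-dimethylbicyclo[3.1.1]hept-2-en-6-yl]-2-methylpropanal
Conditions: (JohnPhos)Au(NCMe)SbF6 (2 mol%), 1,4-dioxane–H2O, 60 °C
Reagents that add atoms: water, O
Why: Gold-catalysed Markovnikov hydration of the terminal alkyne should give the methyl ketone under acid-free conditions that leave the alkene, the aldehyde and the allylic silyl ether alone.

Step 18
Reactants: 26 2-[7-acetyl-4-[(tert-butyldimethylsilyl)oxy]-2,7-dimethylbicyclo[3.1.1]hept-2-en-6-yl]-2-methylpropanal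
Product: 28 tricyclic enone (C1 ketone; C2=C3; C4 gem-dimethyl; C7 silyl ether; C8=C9), via aldol 27 (not isolated)
Conditions: KOH, MeOH, rt → 50 °C
Reagents that add atoms: none
Why: Intramolecular aldol condensation, 7-(enolendo)-exo-trig, which can only give the cycloheptenone because the ketone enolises solely toward its methyl group (C2), the aldehyde (C3) has no α-hydrogen, and the cis-1,3 arrangement on the cyclobutane holds the two arms together.

Step 19
Reactants: 28 tricyclic enone
Product: 29 tricyclic (1R)-allylic alcohol (C1 OH on the side of C6; C2=C3; C7 silyl ether)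
Conditions: (S)-2-methyl-CBS-oxazaborolidine (0.3 equiv), catecholborane, toluene, −78 °C
Reagents that add atoms: none
Why: Corey–Bakshi–Shibata reduction of the enone, 1,2-selective, in which the quaternary C11 should act as the large and the CH=CH arm as the small substituent, so that the (S)-catalyst delivers hydride to the face of C10 and sets C1 as in the target.

Step 20
Reactants: 29 tricyclic (1R)-allylic alcohol; 30 angelic acid
Product: 32 C1 angelate of 29 (C7 silyl ether), via mixed anhydride 31 (not isolated)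
Conditions: 2,4,6-Cl3C6H2COCl, Et3N, toluene, rt; then 29, 80 °C
Reagents that add atoms: none
Why: Yamaguchi-type esterification through the 2,4,6-trichlorobenzoic mixed anhydride without a nucleophilic catalyst, a protocol that acylates hindered alcohols with angelic acid without Z to E isomerisation.

Step 21
Reactants: 32 C1 angelate (C7 silyl ether)
Product: 33 C1 angelate with free C7 hydroxyl
Conditions: Bu4NF, AcOH, THF, rt
Reagents that add atoms: none
Why: Buffered fluoride desilylation, which cannot cause acyl migration because no free hydroxyl neighbours the angelate.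

Step 22
Reactants: 33 C1 angelate with free C7 hydroxyl
Product: 34 C1 angelate C7 enone (C2=C3 still present)
Conditions: MnO2, CH2Cl2, rt
Reagents that add atoms: none
Why: Manganese dioxide oxidation of the allylic alcohol should give the C7 enone and thereby make C8=C9 electron-poor before the dihydroxylation.

Step 23
Reactants: 34 C1 angelate C7 enone
Product: 35 C2,C3-diol C1 angelate (both hydroxyls trans to the C1 oxygen)
Conditions: OsO4 (5 mol%), N-methylmorpholine N-oxide, acetone–H2O, rt
Reagents that add atoms: osmium tetroxide, O=[Os](=O)(=O)=O; N-methylmorpholine N-oxide, C[N+]1([O-])CCOCC1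
Why: Upjohn dihydroxylation, selective for C2=C3 as the only alkene not conjugated to a carbonyl, with OsO4 adding anti to the allylic C1 ester (Kishi's rule) to set C2 and C3.

Step 24
Reactants: 35 C2,C3-diol C1 angelate; 36 3-methylbutanoyl chloride
Product: 37 target (C1 angelate; C2 isovalerate; C3 hydroxyl)
Conditions: pyridine, CH2Cl2, −20 °C
Reagents that add atoms: none
Why: Site-selective acylation, in which the neopentylic C3 hydroxyl next to CMe2 should react much more slowly than the C2 hydroxyl, so that one equivalent of acid chloride gives the C2 isovalerate.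

Compound list
1 | 3-ethoxycyclohex-2-en-1-one | CCOC1=CC(=O)CCC1 | starting material
2 | trimethylsilylacetylene | C#C[Si](C)(C)C | starting material
3 | 3-ethoxy-1-[(trimethylsilyl)ethynyl]cyclohex-2-en-1-ol (racemic) | CCOC1=CC(O)(C#C[Si](C)(C)C)CCC1 | intermediate (not isolated)
4 | 3-[(trimethylsilyl)ethynyl]cyclohex-2-en-1-one | O=C1C=C(C#C[Si](C)(C)C)CCC1 | intermediate
5 | (S)-3-methyl-3-[(trimethylsilyl)ethynyl]cyclohexan-1-one | O=C1C[C@@](C)(C#C[Si](C)(C)C)CCC1 | intermediate
6 | (S)-5-methyl-5-[(trimethylsilyl)ethynyl]cyclohex-2-en-1-one | O=C1C[C@@](C)(C#C[Si](C)(C)C)CC=C1 | intermediate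
7 | (5S)-1,5-dimethyl-5-[(trimethylsilyl)ethynyl]cyclohex-2-en-1-ol, both C1 epimers | CC1(O)C[C@@](C)(C#C[Si](C)(C)C)CC=C1 | intermediate
8 | (R)-3,5-dimethyl-5-[(trimethylsilyl)ethynyl]cyclohex-2-en-1-one | O=C1C=C(C)C[C@@](C)(C#C[Si](C)(C)C)C1 | intermediate
9 | allyl bromide | C=CCBr | starting material
10 | (5R,6R)-6-allyl-3,5-dimethyl-5-[(trimethylsilyl)ethynyl]cyclohex-2-en-1-one, allyl trans to the 5-methyl | O=C1C=C(C)C[C@@](C)(C#C[Si](C)(C)C)[C@H]1CC=C | intermediate
11 | 2-[(1R,6R)-4,6-dimethyl-2-oxo-6-[(trimethylsilyl)ethynyl]cyclohex-3-en-1-yl]acetaldehyde | O=C1C=C(C)C[C@@](C)(C#C[Si](C)(C)C)[C@H]1CC=O | intermediate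
12 | 6-hydroxy-4,8-dimethyl-8-[(trimethylsilyl)ethynyl]bicyclo[3.2.1]oct-3-en-2-one, alkynyl syn to the two-carbon bridge, 8-methyl syn to the enone bridge, 6-OH epimers | C1C(O)[C@@H]2C(C)=CC(=O)[C@H]1[C@]2(C)C#C[Si](C)(C)C | intermediate
13 | 4,8-dimethyl-8-[(trimethylsilyl)ethynyl]bicyclo[3.2.1]oct-3-ene-2,6-dione, alkynyl syn to the two-carbon bridge | C1C(=O)[C@@H]2C(C)=CC(=O)[C@H]1[C@]2(C)C#C[Si](C)(C)C | intermediate
14 | 4,8-dimethyl-7-(trifluoroacetyl)-8-[(trimethylsilyl)ethynyl]bicyclo[3.2.1]oct-3-ene-2,6-dione | O=C(C1C(=O)[C@@H]2C(C)=CC(=O)[C@H]1[C@]2(C)C#C[Si](C)(C)C)C(F)(F)F | intermediate (not isolated)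
15 | 7-diazo-4,8-dimethyl-8-[(trimethylsilyl)ethynyl]bicyclo[3.2.1]oct-3-ene-2,6-dione | [N-]=[N+]=C1C(=O)[C@@H]2C(C)=CC(=O)[C@H]1[C@]2(C)C#C[Si](C)(C)C | intermediate
16 | 7-diazo-2-hydroxy-4,8-dimethyl-8-[(trimethylsilyl)ethynyl]bicyclo[3.2.1]oct-3-en-6-one, 2-OH on the face of the one-carbon bridge | [N-]=[N+]=C1C(=O)[C@@H]2C(C)=C[C@@H](O)[C@H]1[C@]2(C)C#C[Si](C)(C)C | intermediate
17 | 2-[(tert-butyldimethylsilyl)oxy]-7-diazo-4,8-dimethyl-8-[(trimethylsilyl)ethynyl]bicyclo[3.2.1]oct-3-en-6-one (key-step precursor) | [N-]=[N+]=C1C(=O)[C@@H]2C(C)=C[C@@H](O[Si](C)(C)C(C)(C)C)[C@H]1[C@]2(C)C#C[Si](C)(C)C | intermediate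
18 | 4-[(tert-butyldimethylsilyl)oxy]-2,7-dimethyl-6-(oxomethylidene)-7-[(trimethylsilyl)ethynyl]bicyclo[3.1.1]hept-2-ene (ketene) | O=C=C2[C@H]3[C@H](O[Si](C)(C)C(C)(C)C)C=C(C)[C@@H]2[C@@]3(C)C#C[Si](C)(C)C | intermediate (not isolated)
19 | methyl 4-[(tert-butyldimethylsilyl)oxy]-2,7-dimethyl-7-[(trimethylsilyl)ethynyl]bicyclo[3.1.1]hept-2-ene-6-carboxylate | COC(=O)[C@@H]2[C@H]3[C@H](O[Si](C)(C)C(C)(C)C)C=C(C)[C@@H]2[C@@]3(C)C#C[Si](C)(C)C | intermediate (not isolated)
20 | methyl 4-[(tert-butyldimethylsilyl)oxy]-7-ethynyl-2,7-dimethylbicyclo[3.1.1]hept-2-ene-6-carboxylate, ester and ethynyl cis on the cyclobutane and anti to the three-carbon bridge, silyloxy on the face of the ethynyl-bearing bridge (key-step product) | COC(=O)[C@@H]2[C@H]3[C@H](O[Si](C)(C)C(C)(C)C)C=C(C)[C@@H]2[C@@]3(C)C#C | intermediate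
21 | N-methoxy-N-methyl amide of the acid of 20 (Weinreb amide) | CON(C)C(=O)[C@@H]2[C@H]3[C@H](O[Si](C)(C)C(C)(C)C)C=C(C)[C@@H]2[C@@]3(C)C#C | intermediate (not isolated)
22 | 1-[4-[(tert-butyldimethylsilyl)oxy]-7-ethynyl-2,7-dimethylbicyclo[3.1.1]hept-2-en-6-yl]ethan-1-one | CC(=O)[C@@H]2[C@H]3[C@H](O[Si](C)(C)C(C)(C)C)C=C(C)[C@@H]2[C@@]3(C)C#C | intermediate
23 | methyl enol ether of 24 (E/Z mixture) | COC=C(C)[C@@H]2[C@H]3[C@H](O[Si](C)(C)C(C)(C)C)C=C(C)[C@@H]2[C@@]3(C)C#C | intermediate (not isolated)
24 | 2-[4-[(tert-butyldimethylsilyl)oxy]-7-ethynyl-2,7-dimethylbicyclo[3.1.1]hept-2-en-6-yl]propanal, C4 epimers | O=CC(C)[C@@H]2[C@H]3[C@H](O[Si](C)(C)C(C)(C)C)C=C(C)[C@@H]2[C@@]3(C)C#C | intermediate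
25 | 2-[4-[(tert-butyldimethylsilyl)oxy]-7-ethynyl-2,7-dimethylbicyclo[3.1.1]hept-2-en-6-yl]-2-methylpropanal | O=CC(C)(C)[C@@H]2[C@H]3[C@H](O[Si](C)(C)C(C)(C)C)C=C(C)[C@@H]2[C@@]3(C)C#C | intermediate
26 | 2-[7-acetyl-4-[(tert-butyldimethylsilyl)oxy]-2,7-dimethylbicyclo[3.1.1]hept-2-en-6-yl]-2-methylpropanal | O=CC(C)(C)[C@@H]2[C@H]3[C@H](O[Si](C)(C)C(C)(C)C)C=C(C)[C@@H]2[C@@]3(C)C(C)=O | intermediate
27 | tricyclic β-hydroxy ketone (C1 ketone, C3 hydroxyl as epimers, C7 silyl ether) | O=C1CC(O)C(C)(C)[C@@H]2[C@H]3[C@H](O[Si](C)(C)C(C)(C)C)C=C(C)[C@@H]2[C@@]13C | intermediate (not isolated)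
28 | tricyclic enone (C1 ketone, C2=C3, C4 gem-dimethyl, C7 silyl ether, C8=C9; ring fusion as in the target) | O=C1C=CC(C)(C)[C@@H]2[C@H]3[C@H](O[Si](C)(C)C(C)(C)C)C=C(C)[C@@H]2[C@@]13C | intermediate
29 | tricyclic (1R)-allylic alcohol (C1 hydroxyl on the side of C6, C2=C3, C7 silyl ether) | O[C@@H]1C=CC(C)(C)[C@@H]2[C@H]3[C@H](O[Si](C)(C)C(C)(C)C)C=C(C)[C@@H]2[C@@]13C | intermediate
30 | angelic acid, (Z)-2-methylbut-2-enoic acid | C/C=C(/C)C(=O)O | starting material
31 | angelic 2,4,6-trichlorobenzoic anhydride | C/C=C(/C)C(=O)OC(=O)c1c(Cl)cc(Cl)cc1Cl | intermediate (not isolated)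
32 | C1 angelate of 29 (C2=C3, C7 silyl ether) | C/C=C(/C)C(=O)O[C@@H]1C=CC(C)(C)[C@@H]2[C@H]3[C@H](O[Si](C)(C)C(C)(C)C)C=C(C)[C@@H]2[C@@]13C | intermediate
33 | C1 angelate with free C7 hydroxyl (C2=C3) | C/C=C(/C)C(=O)O[C@@H]1C=CC(C)(C)[C@@H]2[C@H]3[C@H](O)C=C(C)[C@@H]2[C@@]13C | intermediate
34 | C1 angelate C7 enone (C2=C3) | C/C=C(/C)C(=O)O[C@@H]1C=CC(C)(C)[C@@H]2[C@H]3C(=O)C=C(C)[C@@H]2[C@@]13C | intermediate
35 | C2,C3-diol C1 angelate C7 enone (C2 and C3 hydroxyls cis to each other and trans to the C1 oxygen) | C/C=C(/C)C(=O)O[C@@H]1[C@@H](O)[C@@H](O)C(C)(C)[C@@H]2[C@H]3C(=O)C=C(C)[C@@H]2[C@@]13C | intermediate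
36 | 3-methylbutanoyl chloride (isovaleryl chloride) | CC(C)CC(=O)Cl | starting material
37 | CNP0251293.1 (C1 angelate, C2 isovalerate, C3 hydroxyl) | C/C=C(/C)C(=O)O[C@@H]1[C@@H](OC(=O)CC(C)C)[C@@H](O)C(C)(C)[C@@H]2[C@H]3C(=O)C=C(C)[C@@H]2[C@@]13C | target

Total step count: 24 (12 before the key step, the key step, 11 after).
Longest linear sequence: 24 steps, from 1 and 2 to 37.

Steps most likely to fail

1. Step 8, the intramolecular vinylogous aldol. The reversible closure may rest on the side of the open keto aldehyde. It may also leak into attack through C8 or into Michael addition of the aldehyde enolate at C9, or equilibrate toward the bicycle that has the C11 methyl beside the new bridge. The fallback sets out from 6 and returns at 12: the two-carbon unit is attached before the enone transposition and the ring is closed by an irreversible alkylation. The kinetic lithium enolate of 6 (LiN(i-Pr)2, THF, −78 °C; deprotonation at the CH2 between carbonyl and quaternary carbon, the future C10) is added to anhydrous chloroacetaldehyde and quenched cold to give the chlorohydrin F1, with the new bond expected anti to the C11 methyl. Silylation (t-BuMe2SiOTf, 2,6-lutidine) gives the silyl ether F2. MeLi adds to the ketone to give the tertiary allylic alcohol F3, and pyridinium chlorochromate transposes it to the enone F4, which now carries the arm on C10. LiN(i-Pr)2 then forms the C6 enolate, which displaces chloride (NaI, DMPU, −78 °C → rt; 5-exo-tet) to give the bicyclic silyl ether F5. HCl in MeOH frees the alcohol 12.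

2. Step 13, the photochemical Wolff contraction. The carbene may insert into the O–H bond of methanol instead of rearranging, or the enol may be protonated beside C11 and give the C5 epimer, which cannot close the seven-membered ring. The fallback sets out from 17 and returns at 20. HBr (1 equiv, Et2O, −78 °C) converts the diazo ketone into the α-bromo ketone F6, with bromine expected exo, away from the C7–C9 bridge. NaOMe in MeOH then effects a semibenzilic (quasi-Favorskii) ring contraction: C10 is a bridgehead, so no cyclopropanone can form; methoxide adds to the C4 carbonyl and C10 shifts to C5 with inversion and loss of bromide. This forms the same C5–C10 bond and the same C5 configuration, and the methoxide also removes the alkynyl silyl group to give 20.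

3. Step 17, the gold-catalysed hydration. Hydration may stall at the neopentylic alkyne, or the cationic gold catalyst may ionise the allylic silyl ether. The fallback sets out from 25 and returns at 26. Semi-hydrogenation (H2, Pd/CaCO3 poisoned with Pb(OAc)2, quinoline) gives the vinyl compound F7. Tsuji–Wacker oxidation (PdCl2, CuCl, O2, DMF–H2O) then converts the monosubstituted alkene into the methyl ketone 26, leaving the trisubstituted alkene and the aldehyde alone.

Further compounds
F1 | step 8 | (5S,6R)-6-(2-chloro-1-hydroxyethyl)-5-methyl-5-[(trimethylsilyl)ethynyl]cyclohex-2-en-1-one (chlorohydrin, carbinol epimers, side chain trans to the 5-methyl) | O=C1[C@@H](C(O)CCl)[C@@](C)(C#C[Si](C)(C)C)CC=C1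
F2 | step 8 | tert-butyldimethylsilyl ether of F1 | O=C1[C@@H](C(CCl)O[Si](C)(C)C(C)(C)C)[C@@](C)(C#C[Si](C)(C)C)CC=C1
F3 | step 8 | 6-[1-[(tert-butyldimethylsilyl)oxy]-2-chloroethyl]-1,5-dimethyl-5-[(trimethylsilyl)ethynyl]cyclohex-2-en-1-ol (tertiary allylic alcohol, C1 epimers) | CC1(O)[C@@H](C(CCl)O[Si](C)(C)C(C)(C)C)[C@@](C)(C#C[Si](C)(C)C)CC=C1
F4 | step 8 | 4-[1-[(tert-butyldimethylsilyl)oxy]-2-chloroethyl]-3,5-dimethyl-5-[(trimethylsilyl)ethynyl]cyclohex-2-en-1-one (transposed enone) | O=C1C=C(C)[C@@H](C(CCl)O[Si](C)(C)C(C)(C)C)[C@@](C)(C#C[Si](C)(C)C)C1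
F5 | step 8 | 6-[(tert-butyldimethylsilyl)oxy]-4,8-dimethyl-8-[(trimethylsilyl)ethynyl]bicyclo[3.2.1]oct-3-en-2-one (silyl ether of 12) | C1C(O[Si](C)(C)C(C)(C)C)[C@@H]2C(C)=CC(=O)[C@H]1[C@]2(C)C#C[Si](C)(C)C
F6 | step 13 | 7-exo-bromo-2-[(tert-butyldimethylsilyl)oxy]-4,8-dimethyl-8-[(trimethylsilyl)ethynyl]bicyclo[3.2.1]oct-3-en-6-one | Br[C@H]1C(=O)[C@@H]2C(C)=C[C@@H](O[Si](C)(C)C(C)(C)C)[C@H]1[C@]2(C)C#C[Si](C)(C)C
F7 | step 17 | 2-[4-[(tert-butyldimethylsilyl)oxy]-7-ethenyl-2,7-dimethylbicyclo[3.1.1]hept-2-en-6-yl]-2-methylpropanal | O=CC(C)(C)[C@@H]2[C@H]3[C@H](O[Si](C)(C)C(C)(C)C)C=C(C)[C@@H]2[C@@]3(C)C=C
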